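## The problem

Target 23 is a 2,3-trans-2,3-dihydrobenzofuran. C2 (R) carries a 1-formylvinyl group, C3 (S) an isovalerate, and C5 an (R)-1-acyloxyethyl group whose acyl part is (R)-2-methylbutanoyl. The two ring stereocentres are neighbours and one can be set from the other; the carbinol on C5 and the α-carbon of the 2-methylbutanoate are too remote to be induced and are best brought in as enantiopure pieces. Both benzylic C–O bonds are fragile: the C3 ester is ortho-related and the side-chain ester para-related to the ring oxygen, so either ionises under protic or strong Lewis acid, and loss of the C3 acyloxy group with H2 aromatises the heterocycle to a benzofuran. The enal is a reactive Michael acceptor, the aldehyde that precedes it can expel the ring phenoxide from its β-carbon, and the 2-methylbutanoate α-centre will not tolerate strong base. The feature that invites a de novo arene synthesis is the substitution pattern of the benzene ring. O1 on C7a and C3 on C3a are adjacent, the carbinol sits on C5 para to O1, and C4, C6 and C7 are unsubstituted. The six ring carbons can therefore be read as three alkynes: C7a≡C7 (an ynol ether on O1), C3a≡C4 (an ethynyl group on C3) and C5≡C6 (a but-3-yn-2-yl ester), the first two tied by the chain O1–C2–C3. Two consequences follow. An ynol ether cannot sit on a carbon that also bears a vinyl group, because allyl alkynyl ethers rearrange sigmatropically far below room temperature, so the formylvinyl group has to be grown from a saturated arm after the ring exists. And whatever steers the third alkyne to C5 must later leave C7 without acid.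

## Retrosynthesis

**Exocyclic C=CH2 bond.** Target 23 is cut at the methylene carbon, which leads to aldehyde 21 (arm CH2–CHO on C2) and a one-carbon iminium electrophile. The neighbouring cut, allylic oxidation of a 2-isopropenyl group, would need an alkene next to C2 during the ring synthesis, which the ynol ether forbids, or a tertiary alcohol dehydration of uncertain regiochemistry. Aldehyde 21 comes from alcohol 20 and that from silyl ether 19. The forward sequence must use only mild base and a buffered fluoride source.

**C7–H bond.** Compound 19 is traced to aryl iodide 18 and that to aryl silane 17. The silicon is the regiochemical control element of the ring synthesis. Its removal by acid is excluded by the two benzylic esters, so the C–Si bond is exchanged for C–I by ipso-substitution at low temperature and the iodide is reduced under neutral radical conditions.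

**Benzene and dihydrofuran rings.** Compound 17 is cut at C3a–C7a, C4–C5 and C6–C7 into diyne 16 and alkyne ester 3. Against cuts that open only the heterocycle, this one is convergent, forms both rings at once and creates no stereocentre, so all four centres are settled on acyclic, purifiable material. The C3 isovalerate is already in 16, which avoids any later protecting-group exchange at the sensitive benzylic position. The forward reaction has to be cross-selective, regioselective (carbinol at C5, not C6) and run near room temperature.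

**Side-chain ester.** Alkyne ester 3 is cut at the ester C–O bond into alcohol 1 and acid 2, both commercial single enantiomers.

**C3–C(sp) bond.** Diyne 16 is cut between C3 and the ethynyl group and at the acyl oxygen, giving aldehyde 14. The order matters: ynol ether formation uses n-BuLi and would metalate and silylate a terminal alkyne as well, so the ethynyl group must arrive after the silylated ynol ether is in place. The forward step needs Felkin-type (3,4-anti) addition of an ethynyl Grignard reagent and acylation of the alkoxide in the same flask.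

**Ynol ether.** Aldehyde 14 comes from alcohol 13, and the C(sp)–O bond of 13 is traced through dichlorovinyl ether 10 and its trityl ether 9 to secondary alcohol 7. Once the ynol ether exists neither acid nor fluoride can be used, so the primary hydroxyl is released at the robust dichlorovinyl ether stage and carried through the lithiation as its alkoxide.

**Chiral pool.** Alcohol 7 is a differentially protected (R)-butane-1,2,4-triol, reached from diol 6, acetonide 5 and commercial dioxolane 4. The stereocentre of 4 becomes C2 of the target and no bond to it is ever broken.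

## Roads not taken

Alternative 1: The cut is C2–C3. The allenyl aryl ether aldehyde A1 would be treated with CuCl, a chiral bisphosphine, NaOt-Bu and B2pin2. Borylcupration of the terminal allene double bond gives a 2-borylallylcopper, which must attack the ortho aldehyde through its oxygen-bearing carbon to close the dihydrofuran and give A2.
- Merits: the arene is bought, both ring stereocentres come from the catalyst in the ring-closing step, and the route is the shortest on paper.
- Weak points: the trans relationship is decided in a bicyclic transition state for which an aryloxy-substituted allylcopper has no close analogy, and cis closure is a real possibility. Alkoxide base and boron alkoxides sit next to an epimerisable ester. After the key step the C–B bond still has to become C–CHO (one-carbon homologation and oxidation) and C3 has to be acylated.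
- Comparison: this road is better in step count and needs no silicon removal. The chosen plan sets against it a relative configuration fixed before any ring is formed and an enal that arrives in a single one-carbon step.

Alternative 2: The cut is the O1–C2 bond, made by migration of the ring oxygen in chromanol A3. Triflation of the C3 hydroxyl (Tf2O, hindered pyridine) lets the pyran oxygen displace the triflate with inversion. The resulting tertiary cation loses a methyl proton and gives the ring-contracted isopropenyl compound A4, which needs only SeO2 allylic oxidation to reach the target.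
- Merits: A3 belongs to a class reached by highly reliable asymmetric epoxidation chemistry, the trans geometry follows stereospecifically, and the C3 ester and the isopropenyl group are in place at once. This is the shortest of the three.
- Weak points: the cationic manifold can partition. Proton loss toward the ring gives an enol ether and then a benzofuran, the neighbouring ester can participate through a dioxolanylium ion, and plain elimination competes. Triflic acid equivalents are generated beside a para-alkoxybenzylic ester. The last step is a SeO2 oxidation on a molecule with two ionisable benzylic esters, a reaction that often stops at the allylic alcohol or over-oxidises.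
- Comparison: in length and in the quality of its asymmetric step this road is better. The chosen plan sets against it that no carbocation is generated next to ionisable esters and that the aldehyde carbon is added as a separate unit under mild base.

Alternative 3: The cut is C3–C3a. The iodoaryl α-aryloxy aldehyde A5 would be treated with CrCl2 and catalytic NiCl2; the arylchromium species adds to the tethered aldehyde and gives carbinol A6.
- Merits: a known reaction type, neutral and tolerant of esters, with the arene bought.
- Weak points: the C3 configuration is created in the ring closure under substrate control alone. A5 is hindered and configurationally labile. Four further steps follow, among them dehydration of a tertiary alcohol (isopropenyl against the conjugated enol ether) and SeO2 oxidation. Chromium is used in excess.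
- Comparison: this road carries less risk in its key step and is better in that respect; its length is similar. The chosen plan sets against it convergence (two rings and three bonds in one catalytic step from two chiral-pool fragments) and an end game without dehydration or selenium. The same C3–C3a closure, adapted to the two-carbon arm, is kept in reserve as the fallback for step 10.

Key step: step 10

Remark: the target SMILES is read as the (2R,3S)-trans isomer with (1R)-carbinol and (2R)-acyl centres; C2 of the target is C4 of dioxolane 4.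

## Route

Step 1
Reactants: 1 (2R)-but-3-yn-2-ol; 2 (2R)-2-methylbutanoic acid
Product: 3 (2R)-but-3-yn-2-yl (2R)-2-methylbutanoate
Conditions: DCC, 4-(dimethylamino)pyridine (cat.), CH2Cl2, 0 °C to rt
Reagents that add atoms: none
Why: Steglich esterification; carbodiimide activation with catalytic acyl-transfer base at 0 °C acylates the propargylic alcohol without breaking a bond at either stereocentre, and the α-branched acid is not expected to epimerise under these conditions.

Step 2
Reactants: 4 2-[(4R)-2,2-dimethyl-1,3-dioxolan-4-yl]ethan-1-ol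
Product: 5 triisopropyl{2-[(4R)-2,2-dimethyl-1,3-dioxolan-4-yl]ethoxy}silane
Conditions: i-Pr3SiCl, imidazole, CH2Cl2, rt
Reagents that add atoms: triisopropylsilyl chloride, CC(C)[Si](Cl)(C(C)C)C(C)C
Why: Silylation of a primary alcohol; the triisopropylsilyl group is chosen because it survives the acid of steps 3 and 6 and the strong bases of steps 5 and 7, is the silyl group least prone to O-to-O migration onto a neighbouring alkoxide, and has no aryl–silicon bond that step 11 could attack.

Step 3
Reactants: 5 triisopropyl{2-[(4R)-2,2-dimethyl-1,3-dioxolan-4-yl]ethoxy}silane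
Product: 6 (2R)-4-[(triisopropylsilyl)oxy]butane-1,2-diol
Conditions: AcOH–H2O (4:1), 40 °C
Reagents that add atoms: none
Why: Acid-catalysed acetal hydrolysis; a primary triisopropylsilyl ether is stable to aqueous acetic acid, and the stereocentre is untouched.

Step 4
Reactants: 6 (2R)-4-[(triisopropylsilyl)oxy]butane-1,2-diol
Product: 7 (2R)-4-[(triisopropylsilyl)oxy]-1-(trityloxy)butan-2-ol
Conditions: Ph3CCl, Et3N, 4-(dimethylamino)pyridine (cat.), CH2Cl2, rt
Reagents that add atoms: trityl chloride, ClC(c1ccccc1)(c1ccccc1)c1ccccc1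
Why: Sterically controlled tritylation of the primary hydroxyl of a 1,2-diol; trityl cannot migrate to the neighbouring alkoxide in step 5 and comes off under acid that the dichlorovinyl ether tolerates.

Step 5
Reactants: 7 (2R)-4-[(triisopropylsilyl)oxy]-1-(trityloxy)butan-2-ol
Product: 9 triisopropyl{[(3R)-3-{[(E)-1,2-dichloroethenyl]oxy}-4-(trityloxy)butyl]oxy}silane, via potassium alkoxide 8 (not isolated)
Conditions: KH, THF, 0 °C; then Cl2C=CHCl, −50 °C to rt
Reagents that add atoms: trichloroethylene, ClC=C(Cl)Cl
Why: First stage of the dichlorovinyl ether route to ynol ethers; base turns trichloroethylene into dichloroacetylene, the alkoxide adds to it and the vinyl anion is protonated to the (E)-1,2-dichlorovinyl ether, with the C–O bond of the stereocentre left intact.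

Step 6
Reactants: 9 triisopropyl{[(3R)-3-{[(E)-1,2-dichloroethenyl]oxy}-4-(trityloxy)butyl]oxy}silane
Product: 10 (2R)-2-{[(E)-1,2-dichloroethenyl]oxy}-4-[(triisopropylsilyl)oxy]butan-1-ol
Conditions: p-toluenesulfonic acid monohydrate (cat.), MeOH–CH2Cl2 (1:1), 0 °C
Reagents that add atoms: none
Why: Acid-catalysed detritylation with capture of the trityl cation by methanol; the doubly chlorinated enol ether is too electron-poor to be protonated under these conditions, so this is the last point at which acid can be used to free the primary hydroxyl.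

Step 7
Reactants: 10 (2R)-2-{[(E)-1,2-dichloroethenyl]oxy}-4-[(triisopropylsilyl)oxy]butan-1-ol
Product: 13 (2R)-4-[(triisopropylsilyl)oxy]-2-{[(trimethylsilyl)ethynyl]oxy}butan-1-ol, via dilithio alkoxide-acetylide 11 (not isolated), via O,C-bis(trimethylsilyl) derivative 12 (not isolated)
Conditions: n-BuLi (3.3 equiv), THF, −78 to −40 °C; Me3SiCl (2.5 equiv), −78 to 0 °C; then K2CO3 (cat.), MeOH, 0 °C, 10 min
Reagents that add atoms: chlorotrimethylsilane, C[Si](C)(C)Cl
Why: Second stage of the ynol ether synthesis; n-BuLi eliminates HCl and exchanges the remaining chlorine to give the lithium alkoxyacetylide (the hydroxyl rides along as its lithium alkoxide), silylation caps both, and brief carbonate methanolysis cleaves the primary O–Si bond much faster than the C(sp)–Si bond. Because no other alkyne is present yet, silicon can end up only on the ynol ether terminus.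

Step 8
Reactants: 13 (2R)-4-[(triisopropylsilyl)oxy]-2-{[(trimethylsilyl)ethynyl]oxy}butan-1-ol
Product: 14 (2R)-4-[(triisopropylsilyl)oxy]-2-{[(trimethylsilyl)ethynyl]oxy}butanal
Conditions: Dess–Martin periodinane, pyridine, CH2Cl2, 0 °C to rt
Reagents that add atoms: none
Why: Dess–Martin oxidation buffered with pyridine, the standard way to make α-alkoxy aldehydes without epimerisation; the acid-sensitive ynol ether sees no free acetic acid, and the aldehyde is used at once.

Step 9
Reactants: 14 (2R)-4-[(triisopropylsilyl)oxy]-2-{[(trimethylsilyl)ethynyl]oxy}butanal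
Product: 16 (3S,4R)-6-[(triisopropylsilyl)oxy]-4-{[(trimethylsilyl)ethynyl]oxy}hex-1-yn-3-yl 3-methylbutanoate, via bromomagnesium alkoxide 15 (not isolated)
Conditions: HC≡CMgBr, THF, −78 °C; then (i-BuCO)2O, 4-(dimethylamino)pyridine (cat.), −78 to 0 °C
Reagents that add atoms: ethynylmagnesium bromide, C#C[Mg]Br; 3-methylbutanoic anhydride, CC(C)CC(=O)OC(=O)CC(C)C
Why: Grignard addition to an α-oxygenated aldehyde under polar Felkin–Anh control, then acylation of the alkoxide in the same flask. The ynol ether oxygen is a poor ligand for magnesium, so no chelate should form and attack anti to the C–O bond should favour the 3,4-anti (3S) isomer; the minor epimer is removed by chromatography.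

Step 10
Reactants: 16 (3S,4R)-6-[(triisopropylsilyl)oxy]-4-{[(trimethylsilyl)ethynyl]oxy}hex-1-yn-3-yl 3-methylbutanoate; 3 (2R)-but-3-yn-2-yl (2R)-2-methylbutanoate
Product: 17 (1R)-1-[(2R,3S)-3-[(3-methylbutanoyl)oxy]-2-{2-[(triisopropylsilyl)oxy]ethyl}-7-(trimethylsilyl)-2,3-dihydro-1-benzofuran-5-yl]ethyl (2R)-2-methylbutanoate
Conditions: RhCl(PPh3)3 (5 mol%), 3 (3 equiv), toluene, 40 °C, slow addition of 16
Reagents that add atoms: none
Why: Proposed new method: monovalent rhodium is expected to couple the two tethered alkynes of 16 oxidatively to a bicyclic rhodacyclopentadiene of trivalent rhodium, which forms C3a–C7a and closes the five-membered oxygen ring across the three-atom O1–C2–C3 tether of a 1,6-diyne. Insertion of the terminal alkyne of 3 into the less hindered Rh–C4 bond then forms C4–C5, and reductive elimination forms C6–C7, closes the benzene ring and releases the catalyst. The closest known reaction type is the RhCl(PPh3)3-catalysed crossed [2+2+2] cyclotrimerisation of heteroatom-tethered 1,6-diynes with monoalkynes, in particular of ynamide diynes to indolines, together with the use of silylated alkoxyalkynes as monoalkyne partners in cobalt-mediated cocyclisations; an ynol ether as the tethered component has not been shown. No stereocentre is formed: C2 and C3 lie in the tether and the two centres of 3 are spectators, so all four pass through unchanged. The selectivity that matters is regiochemical, and it is secured by the trimethylsilyl group on the ynol ether terminus, which becomes C7 and makes the substituted carbon of 3 bond to the unhindered C4, placing the carbinol on C5 para to O1. Crossed reaction over diyne oligomerisation is secured by adding 16 slowly to an excess of 3, and 40 °C is well below the temperature at which a secondary alkyl ynol ether loses silylketene by a retro-ene path.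

Step 11
Reactants: 17 (1R)-1-[(2R,3S)-3-[(3-methylbutanoyl)oxy]-2-{2-[(triisopropylsilyl)oxy]ethyl}-7-(trimethylsilyl)-2,3-dihydro-1-benzofuran-5-yl]ethyl (2R)-2-methylbutanoate
Product: 18 (1R)-1-[(2R,3S)-7-iodo-3-[(3-methylbutanoyl)oxy]-2-{2-[(triisopropylsilyl)oxy]ethyl}-2,3-dihydro-1-benzofuran-5-yl]ethyl (2R)-2-methylbutanoate
Conditions: ICl (1.05 equiv), CH2Cl2, −78 °C
Reagents that add atoms: iodine monochloride, ClI
Why: Electrophilic ipso-iododesilylation; the ortho ring oxygen and the β-silicon effect direct the iodine electrophile to C7, and the aprotic conditions at −78 °C should spare both benzylic esters, which a protic protodesilylation would ionise.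

Step 12
Reactants: 18 (1R)-1-[(2R,3S)-7-iodo-3-[(3-methylbutanoyl)oxy]-2-{2-[(triisopropylsilyl)oxy]ethyl}-2,3-dihydro-1-benzofuran-5-yl]ethyl (2R)-2-methylbutanoate
Product: 19 (1R)-1-[(2R,3S)-3-[(3-methylbutanoyl)oxy]-2-{2-[(triisopropylsilyl)oxy]ethyl}-2,3-dihydro-1-benzofuran-5-yl]ethyl (2R)-2-methylbutanoate
Conditions: (Me3Si)3SiH, 2,2'-azobis(2-methylpropionitrile) (cat.), toluene, 80 °C
Reagents that add atoms: none
Why: Radical chain hydrodeiodination; the silyl radical abstracts iodine and the aryl radical takes hydrogen from the silane, under neutral conditions that leave esters, silyl ether and stereocentres alone.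

Step 13
Reactants: 19 (1R)-1-[(2R,3S)-3-[(3-methylbutanoyl)oxy]-2-{2-[(triisopropylsilyl)oxy]ethyl}-2,3-dihydro-1-benzofuran-5-yl]ethyl (2R)-2-methylbutanoate
Product: 20 (1R)-1-[(2R,3S)-2-(2-hydroxyethyl)-3-[(3-methylbutanoyl)oxy]-2,3-dihydro-1-benzofuran-5-yl]ethyl (2R)-2-methylbutanoate
Conditions: Bu4NF, AcOH (1:1), THF, rt
Reagents that add atoms: none
Why: Fluoride desilylation of a primary silyl ether; buffering with acetic acid keeps the medium close to neutral, so neither acyl migration nor ionisation of the benzylic esters is expected.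

Step 14
Reactants: 20 (1R)-1-[(2R,3S)-2-(2-hydroxyethyl)-3-[(3-methylbutanoyl)oxy]-2,3-dihydro-1-benzofuran-5-yl]ethyl (2R)-2-methylbutanoate
Product: 21 (1R)-1-[(2R,3S)-3-[(3-methylbutanoyl)oxy]-2-(2-oxoethyl)-2,3-dihydro-1-benzofuran-5-yl]ethyl (2R)-2-methylbutanoate
Conditions: Dess–Martin periodinane, pyridine, CH2Cl2, 0 °C to rt
Reagents that add atoms: none
Why: Dess–Martin oxidation of the primary alcohol under buffered conditions; the β-aryloxy aldehyde is taken on directly.

Step 15
Reactants: 21 (1R)-1-[(2R,3S)-3-[(3-methylbutanoyl)oxy]-2-(2-oxoethyl)-2,3-dihydro-1-benzofuran-5-yl]ethyl (2R)-2-methylbutanoate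
Product: 23 (1R)-1-[(2R,3S)-3-[(3-methylbutanoyl)oxy]-2-(3-oxoprop-1-en-2-yl)-2,3-dihydro-1-benzofuran-5-yl]ethyl (2R)-2-methylbutanoate, via Mannich base 22 (not isolated)
Conditions: Me2N=CH2 I (Eschenmoser's salt), Et3N, CH2Cl2, rt
Reagents that add atoms: N,N-dimethylmethyleneiminium iodide, C=[N+](C)C.[I-]
Why: Aldehyde α-methylenation by Mannich reaction and β-elimination of dimethylamine; the aldehyde has a single α-carbon, so the 1-formylvinyl group forms unambiguously, and once it is formed no α-hydrogen remains from which the ring phenoxide could be expelled.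

## Compound list

1 | (2R)-but-3-yn-2-ol | C#C[C@@H](C)O | starting material
2 | (2R)-2-methylbutanoic acid | CC[C@@H](C)C(=O)O | starting material
3 | (2R)-but-3-yn-2-yl (2R)-2-methylbutanoate | C#C[C@@H](C)OC(=O)[C@H](C)CC | intermediate
4 | 2-[(4R)-2,2-dimethyl-1,3-dioxolan-4-yl]ethan-1-ol | OCC[C@@H]1COC(C)(C)O1 | starting material
5 | triisopropyl{2-[(4R)-2,2-dimethyl-1,3-dioxolan-4-yl]ethoxy}silane | CC(C)[Si](C(C)C)(C(C)C)OCC[C@@H]1COC(C)(C)O1 | intermediate
6 | (2R)-4-[(triisopropylsilyl)oxy]butane-1,2-diol | CC(C)[Si](C(C)C)(C(C)C)OCC[C@@H](O)CO | intermediate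
7 | (2R)-4-[(triisopropylsilyl)oxy]-1-(trityloxy)butan-2-ol | CC(C)[Si](C(C)C)(C(C)C)OCC[C@@H](O)COC(c1ccccc1)(c1ccccc1)c1ccccc1 | intermediate
8 | potassium (2R)-4-[(triisopropylsilyl)oxy]-1-(trityloxy)butan-2-olate | CC(C)[Si](C(C)C)(C(C)C)OCC[C@@H]([O-])COC(c1ccccc1)(c1ccccc1)c1ccccc1.[K+] | intermediate
9 | triisopropyl{[(3R)-3-{[(E)-1,2-dichloroethenyl]oxy}-4-(trityloxy)butyl]oxy}silane | CC(C)[Si](C(C)C)(C(C)C)OCC[C@@H](O/C(Cl)=C\Cl)COC(c1ccccc1)(c1ccccc1)c1ccccc1 | intermediate
10 | (2R)-2-{[(E)-1,2-dichloroethenyl]oxy}-4-[(triisopropylsilyl)oxy]butan-1-ol | CC(C)[Si](C(C)C)(C(C)C)OCC[C@@H](O/C(Cl)=C\Cl)CO | intermediate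
11 | lithium (2R)-2-[(lithioethynyl)oxy]-4-[(triisopropylsilyl)oxy]butan-1-olate | CC(C)[Si](C(C)C)(C(C)C)OCC[C@@H](OC#C[Li])CO[Li] | intermediate
12 | triisopropyl{[(3R)-4-[(trimethylsilyl)oxy]-3-{[(trimethylsilyl)ethynyl]oxy}butyl]oxy}silane | CC(C)[Si](C(C)C)(C(C)C)OCC[C@@H](OC#C[Si](C)(C)C)CO[Si](C)(C)C | intermediate
13 | (2R)-4-[(triisopropylsilyl)oxy]-2-{[(trimethylsilyl)ethynyl]oxy}butan-1-ol | CC(C)[Si](C(C)C)(C(C)C)OCC[C@@H](OC#C[Si](C)(C)C)CO | intermediate
14 | (2R)-4-[(triisopropylsilyl)oxy]-2-{[(trimethylsilyl)ethynyl]oxy}butanal | CC(C)[Si](C(C)C)(C(C)C)OCC[C@@H](OC#C[Si](C)(C)C)C=O | intermediate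
15 | bromomagnesium (3S,4R)-6-[(triisopropylsilyl)oxy]-4-{[(trimethylsilyl)ethynyl]oxy}hex-1-yn-3-olate | CC(C)[Si](C(C)C)(C(C)C)OCC[C@@H](OC#C[Si](C)(C)C)[C@H](C#C)O[Mg]Br | intermediate
16 | (3S,4R)-6-[(triisopropylsilyl)oxy]-4-{[(trimethylsilyl)ethynyl]oxy}hex-1-yn-3-yl 3-methylbutanoate | CC(C)[Si](C(C)C)(C(C)C)OCC[C@@H](OC#C[Si](C)(C)C)[C@H](C#C)OC(=O)CC(C)C | intermediate
17 | (1R)-1-[(2R,3S)-3-[(3-methylbutanoyl)oxy]-2-{2-[(triisopropylsilyl)oxy]ethyl}-7-(trimethylsilyl)-2,3-dihydro-1-benzofuran-5-yl]ethyl (2R)-2-methylbutanoate | CC(C)[Si](C(C)C)(C(C)C)OCC[C@H]1Oc2c([Si](C)(C)C)cc([C@@H](C)OC(=O)[C@H](C)CC)cc2[C@@H]1OC(=O)CC(C)C | intermediate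
18 | (1R)-1-[(2R,3S)-7-iodo-3-[(3-methylbutanoyl)oxy]-2-{2-[(triisopropylsilyl)oxy]ethyl}-2,3-dihydro-1-benzofuran-5-yl]ethyl (2R)-2-methylbutanoate | CC(C)[Si](C(C)C)(C(C)C)OCC[C@H]1Oc2c(I)cc([C@@H](C)OC(=O)[C@H](C)CC)cc2[C@@H]1OC(=O)CC(C)C | intermediate
19 | (1R)-1-[(2R,3S)-3-[(3-methylbutanoyl)oxy]-2-{2-[(triisopropylsilyl)oxy]ethyl}-2,3-dihydro-1-benzofuran-5-yl]ethyl (2R)-2-methylbutanoate | CC(C)[Si](C(C)C)(C(C)C)OCC[C@H]1Oc2ccc([C@@H](C)OC(=O)[C@H](C)CC)cc2[C@@H]1OC(=O)CC(C)C | intermediate
20 | (1R)-1-[(2R,3S)-2-(2-hydroxyethyl)-3-[(3-methylbutanoyl)oxy]-2,3-dihydro-1-benzofuran-5-yl]ethyl (2R)-2-methylbutanoate | OCC[C@H]1Oc2ccc([C@@H](C)OC(=O)[C@H](C)CC)cc2[C@@H]1OC(=O)CC(C)C | intermediate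
21 | (1R)-1-[(2R,3S)-3-[(3-methylbutanoyl)oxy]-2-(2-oxoethyl)-2,3-dihydro-1-benzofuran-5-yl]ethyl (2R)-2-methylbutanoate | O=CC[C@H]1Oc2ccc([C@@H](C)OC(=O)[C@H](C)CC)cc2[C@@H]1OC(=O)CC(C)C | intermediate
22 | (1R)-1-[(2R,3S)-2-[3-(dimethylamino)-1-oxopropan-2-yl]-3-[(3-methylbutanoyl)oxy]-2,3-dihydro-1-benzofuran-5-yl]ethyl (2R)-2-methylbutanoate (both epimers at the new carbon) | CN(C)CC(C=O)[C@H]1Oc2ccc([C@@H](C)OC(=O)[C@H](C)CC)cc2[C@@H]1OC(=O)CC(C)C | intermediate
23 | (1R)-1-[(2R,3S)-3-[(3-methylbutanoyl)oxy]-2-(3-oxoprop-1-en-2-yl)-2,3-dihydro-1-benzofuran-5-yl]ethyl (2R)-2-methylbutanoate | C=C(C=O)[C@H]1Oc2ccc([C@@H](C)OC(=O)[C@H](C)CC)cc2[C@@H]1OC(=O)CC(C)C | target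

## Step count and least certain steps

Total: 15 steps. Longest linear sequence: 14 steps (4 to 23, steps 2–15); step 1 is a one-step branch that joins at step 10.

**Step 10 (key step).** Most likely to fail through oligomerisation of the diyne or dimerisation of the terminal alkyne outrunning the crossed reaction, through insertion of 3 in the wrong orientation (carbinol at C6), or through rhodium- or heat-induced breakdown of the ynol ether before the metallacycle forms. The fallback uses known reactions only, sets out from alcohol 7 and acid 2 and returns at 19.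
- The sodium alkoxide of 7 (NaH, DMF) displaces fluoride from commercial 1-(4-fluoro-3-iodophenyl)ethanone in a nucleophilic aromatic substitution activated by the para acetyl group. This gives the iodoaryl ether ketone F1 with retention at the carbinol carbon.
- Detritylation (p-toluenesulfonic acid, MeOH) gives the primary alcohol F2, and Dess–Martin oxidation gives the α-aryloxy aldehyde F3.
- Intramolecular Nozaki–Hiyama–Kishi arylation (CrCl2, catalytic NiCl2, DMF) closes the C3–C3a bond selectively at the aldehyde. It should give the trans 3-hydroxy-2,3-dihydrobenzofuran ketone F4, since the C2 arm prefers to eclipse hydrogen and not oxygen in the closing transition state.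
- Acylation with 3-methylbutanoic anhydride gives the keto ester F5.
- Corey–Bakshi–Shibata reduction ((S)-1-methyl-3,3-diphenyl-tetrahydro-1H,3H-pyrrolo[1,2-c][1,3,2]oxazaborole, BH3·SMe2) sets the (R)-carbinol in the benzylic alcohol F6.
- Steglich esterification of F6 with 2 gives 19.

**Step 9.** The likely failure is poor facial selectivity, because an ethynyl Grignard reagent is small and Felkin control may be modest. The fallback sets out from 14 and returns at 16. Addition of HC≡CMgBr with aqueous work-up gives the propargylic alcohol as a mixture of C3 epimers F7. Dess–Martin oxidation converges both to the ynone F8. Midland reduction with B-isopinocampheyl-9-borabicyclo[3.3.1]nonane derived from (+)-α-pinene, a reagent-controlled reduction known for terminal ynones, should give the (3S,4R)-alcohol F9. Acylation with 3-methylbutanoic anhydride and 4-(dimethylamino)pyridine then gives 16.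

**Step 7.** Two processes threaten it: intramolecular attack of the lithium alkoxide on the transient chloroalkynyl ether, and partial loss of the C-silyl group during the O-desilylation. The fallback sets out from diol 6 and returns at 13. The primary hydroxyl is masked as a 4-methoxybenzyl ether by way of the stannylene acetal (Bu2SnO; 4-methoxybenzyl chloride, Bu4NI), giving the ether F10. The two-stage ynol ether synthesis (KH, trichloroethylene; then n-BuLi, Me3SiCl) gives the dichlorovinyl ether F11 and the silylated ynol ether F12. Oxidative removal of the 4-methoxybenzyl group with DDQ in buffered CH2Cl2–water, which needs neither acid nor fluoride, gives 13.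

**Step 15.** The risk is base-induced expulsion of the ring phenoxide from the β-carbon of the enolisable aldehyde (retro-oxa-Michael opening), with epimerisation at C2 or ring-opened by-products. The fallback sets out from 21 and returns at 23, making the C–C bond without free base. Soft enolisation (Me3SiOTf with excess Et3N, −78 °C) gives the trimethylsilyl enol ether F13. F13 reacts with Eschenmoser's salt in CH2Cl2 without added base to give Mannich base 22. Quaternisation with MeI gives the trimethylammonium iodide F14, and aqueous NaHCO3 brings about the Hofmann-type elimination to 23.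

## Further compounds

F1 | step 10 | 1-{3-iodo-4-[((2R)-4-[(triisopropylsilyl)oxy]-1-(trityloxy)butan-2-yl)oxy]phenyl}ethan-1-one | CC(=O)c1ccc(O[C@H](CCO[Si](C(C)C)(C(C)C)C(C)C)COC(c2ccccc2)(c2ccccc2)c2ccccc2)c(I)c1
F2 | step 10 | 1-{4-[((2R)-1-hydroxy-4-[(triisopropylsilyl)oxy]butan-2-yl)oxy]-3-iodophenyl}ethan-1-one | CC(=O)c1ccc(O[C@H](CCO[Si](C(C)C)(C(C)C)C(C)C)CO)c(I)c1
F3 | step 10 | (2R)-2-(4-acetyl-2-iodophenoxy)-4-[(triisopropylsilyl)oxy]butanal | CC(=O)c1ccc(O[C@H](CCO[Si](C(C)C)(C(C)C)C(C)C)C=O)c(I)c1
F4 | step 10 | 1-[(2R,3S)-3-hydroxy-2-{2-[(triisopropylsilyl)oxy]ethyl}-2,3-dihydro-1-benzofuran-5-yl]ethan-1-one | CC(C)[Si](C(C)C)(C(C)C)OCC[C@H]1Oc2ccc(C(C)=O)cc2[C@@H]1O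
F5 | step 10 | (2R,3S)-5-acetyl-2-{2-[(triisopropylsilyl)oxy]ethyl}-2,3-dihydro-1-benzofuran-3-yl 3-methylbutanoate | CC(C)[Si](C(C)C)(C(C)C)OCC[C@H]1Oc2ccc(C(C)=O)cc2[C@@H]1OC(=O)CC(C)C
F6 | step 10 | (2R,3S)-5-[(1R)-1-hydroxyethyl]-2-{2-[(triisopropylsilyl)oxy]ethyl}-2,3-dihydro-1-benzofuran-3-yl 3-methylbutanoate | CC(C)[Si](C(C)C)(C(C)C)OCC[C@H]1Oc2ccc([C@@H](C)O)cc2[C@@H]1OC(=O)CC(C)C
F7 | step 9 | (4R)-6-[(triisopropylsilyl)oxy]-4-{[(trimethylsilyl)ethynyl]oxy}hex-1-yn-3-ol (C3 epimers) | CC(C)[Si](C(C)C)(C(C)C)OCC[C@@H](OC#C[Si](C)(C)C)C(O)C#C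
F8 | step 9 | (4R)-6-[(triisopropylsilyl)oxy]-4-{[(trimethylsilyl)ethynyl]oxy}hex-1-yn-3-one | CC(C)[Si](C(C)C)(C(C)C)OCC[C@@H](OC#C[Si](C)(C)C)C(=O)C#C
F9 | step 9 | (3S,4R)-6-[(triisopropylsilyl)oxy]-4-{[(trimethylsilyl)ethynyl]oxy}hex-1-yn-3-ol | CC(C)[Si](C(C)C)(C(C)C)OCC[C@@H](OC#C[Si](C)(C)C)[C@H](C#C)O
F10 | step 7 | (2R)-1-[(4-methoxybenzyl)oxy]-4-[(triisopropylsilyl)oxy]butan-2-ol | CC(C)[Si](C(C)C)(C(C)C)OCC[C@@H](O)COCc1ccc(OC)cc1
F11 | step 7 | triisopropyl{[(3R)-3-{[(E)-1,2-dichloroethenyl]oxy}-4-[(4-methoxybenzyl)oxy]butyl]oxy}silane | CC(C)[Si](C(C)C)(C(C)C)OCC[C@@H](O/C(Cl)=C\Cl)COCc1ccc(OC)cc1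
F12 | step 7 | triisopropyl{[(3R)-4-[(4-methoxybenzyl)oxy]-3-{[(trimethylsilyl)ethynyl]oxy}butyl]oxy}silane | CC(C)[Si](C(C)C)(C(C)C)OCC[C@@H](OC#C[Si](C)(C)C)COCc1ccc(OC)cc1
F13 | step 15 | (1R)-1-[(2R,3S)-3-[(3-methylbutanoyl)oxy]-2-{2-[(trimethylsilyl)oxy]ethenyl}-2,3-dihydro-1-benzofuran-5-yl]ethyl (2R)-2-methylbutanoate | C[Si](C)(C)OC=C[C@H]1Oc2ccc([C@@H](C)OC(=O)[C@H](C)CC)cc2[C@@H]1OC(=O)CC(C)C
F14 | step 15 | N,N,N-trimethyl-2-[(2R,3S)-3-[(3-methylbutanoyl)oxy]-5-[(1R)-1-{[(2R)-2-methylbutanoyl]oxy}ethyl]-2,3-dihydro-1-benzofuran-2-yl]-3-oxopropan-1-aminium iodide | C[N+](C)(C)CC(C=O)[C@H]1Oc2ccc([C@@H](C)OC(=O)[C@H](C)CC)cc2[C@@H]1OC(=O)CC(C)C.[I-]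
A1 | alternative 1 | (1R)-1-[3-formyl-4-(propa-1,2-dien-1-yloxy)phenyl]ethyl (2R)-2-methylbutanoate | C=C=COc1ccc([C@@H](C)OC(=O)[C@H](C)CC)cc1C=O
A2 | alternative 1 | (1R)-1-[(2R,3S)-3-hydroxy-2-[1-(4,4,5,5-tetramethyl-1,3,2-dioxaborolan-2-yl)ethenyl]-2,3-dihydro-1-benzofuran-5-yl]ethyl (2R)-2-methylbutanoate | CC1(C)OB(OC1(C)C)C(=C)[C@H]1Oc2ccc([C@@H](C)OC(=O)[C@H](C)CC)cc2[C@@H]1O
A3 | alternative 2 | (3R,4S)-3-hydroxy-2,2-dimethyl-6-[(1R)-1-{[(2R)-2-methylbutanoyl]oxy}ethyl]-3,4-dihydro-2H-chromen-4-yl 3-methylbutanoate | CC1(C)Oc2ccc([C@@H](C)OC(=O)[C@H](C)CC)cc2[C@H](OC(=O)CC(C)C)[C@H]1O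
A4 | alternative 2 | (2R,3S)-5-[(1R)-1-{[(2R)-2-methylbutanoyl]oxy}ethyl]-2-(prop-1-en-2-yl)-2,3-dihydro-1-benzofuran-3-yl 3-methylbutanoate | C=C(C)[C@H]1Oc2ccc([C@@H](C)OC(=O)[C@H](C)CC)cc2[C@@H]1OC(=O)CC(C)C
A5 | alternative 3 | (1R)-1-(3-iodo-4-{[(2R)-3-methyl-1-oxo-3-[(triethylsilyl)oxy]butan-2-yl]oxy}phenyl)ethyl (2R)-2-methylbutanoate | CC[Si](CC)(CC)OC(C)(C)[C@H](C=O)Oc1ccc([C@@H](C)OC(=O)[C@H](C)CC)cc1I
A6 | alternative 3 | (1R)-1-[(2S,3S)-3-hydroxy-2-{2-[(triethylsilyl)oxy]propan-2-yl}-2,3-dihydro-1-benzofuran-5-yl]ethyl (2R)-2-methylbutanoate | CC[Si](CC)(CC)OC(C)(C)[C@H]1Oc2ccc([C@@H](C)OC(=O)[C@H](C)CC)cc2[C@@H]1O
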